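**Retrosynthetic overview**
- The CO2H group is carried as a CH2OTBS group and raised to the acid last (TEMPO, then Pinnick), so it can never lactonise onto O7.
- The 11-membered carbocycle is closed at C1–C11 by an intramolecular Nozaki–Hiyama–Kishi reaction of a 2-iodo-1-alkene onto an aldehyde; C11 is then set by oxidation and CBS reduction.
- The (E)-C4=C5 alkene comes from aldol condensation of a γ-lactone with 4-iodopent-4-enal; the lactone is then reduced to a diol whose two hydroxyls become the CH2OTBS group and the isovalerate.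
- The γ-lactone (C7, first stereocentre) comes from ketoreductase reduction of a γ-keto ester made by Stetter addition of an aldehyde (from 3,3-dimethylpentane-1,5-diol) to methyl acrylate.
- Ring order: temporary γ-lactone first (step 4, opened in step 9), 11-membered carbocycle second (step 14).

Assumption: locants follow the target skeleton (C1 = ring carbon bearing =CH2, C2, C3, C4 = ring CH=, C5 bears C12 = CO2H, C6, C7 = CH–O-isovaleryl, C8, C9 = CMe2, C10, C11 = CHOH), and the four numbered starting materials are taken as purchasable.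

**Step 1**
Reactants: 1 3,3-dimethylpentane-1,5-diol
Product: 2 5-[(4-methoxybenzyl)oxy]-3,3-dimethylpentan-1-ol
Conditions: NaH (1.0 equiv), PMBCl (1.0 equiv), n-Bu4NI (cat.), THF/DMF, 0 °C to rt; 1 in 3-fold excess, recovered
Reagents that add atoms: 4-methoxybenzyl chloride, COc1ccc(CCl)cc1
Why: Williamson ether synthesis on a symmetrical diol used in excess gives the mono-PMB ether statistically, and no regiochemistry arises because both hydroxyls are equivalent.

**Step 2**
Reactants: 2 5-[(4-methoxybenzyl)oxy]-3,3-dimethylpentan-1-ol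
Product: 3 5-[(4-methoxybenzyl)oxy]-3,3-dimethylpentanal
Conditions: TEMPO (10 mol%), PhI(OAc)2 (1.1 equiv), CH2Cl2, rt
Reagents that add atoms: none
Why: TEMPO/PhI(OAc)2 (oxoammonium) oxidation stops at the aldehyde and leaves the PMB ether untouched.

**Step 3**
Reactants: 3 5-[(4-methoxybenzyl)oxy]-3,3-dimethylpentanal; 4 methyl acrylate
Product: 5 methyl 8-[(4-methoxybenzyl)oxy]-6,6-dimethyl-4-oxooctanoate
Conditions: 3-benzyl-5-(2-hydroxyethyl)-4-methylthiazolium chloride (20 mol%), Et3N (0.5 equiv), 1,4-dioxane, 80 °C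
Reagents that add atoms: none
Why: Stetter reaction, in which the thiazolium-derived carbene turns the aldehyde into an acyl-anion equivalent that adds 1,4 to the acrylate and gives the achiral γ-keto ester in one step.

**Step 4**
Reactants: 5 methyl 8-[(4-methoxybenzyl)oxy]-6,6-dimethyl-4-oxooctanoate
Product: 7 (5R)-5-{4-[(4-methoxybenzyl)oxy]-2,2-dimethylbutyl}oxolan-2-one, via hydroxy ester 6 (not isolated)
Conditions: (R)-selective ketoreductase (KRED), NADP+ (cat.), i-PrOH (cosubstrate), phosphate buffer pH 7, 30 °C; extract; then TsOH (5 mol%), CH2Cl2, rt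
Reagents that add atoms: none
Why: Biocatalytic asymmetric ketone reduction by a ketoreductase (NADPH-dependent carbonyl reductase, oxidoreductase class), picked from an enantiocomplementary panel for the (R)-alcohol, sets the first stereocentre (C7) by hydride delivery to one face of the prochiral ketone, and the γ-hydroxy ester then closes by acid-catalysed lactonisation.

**Step 5**
Reactants: 8 pent-4-yn-1-ol
Product: 9 4-iodopent-4-en-1-ol
Conditions: NaI, TMSCl, H2O, MeCN, rt
Reagents that add atoms: sodium iodide, [Na+].[I-]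
Why: Markovnikov hydroiodination of the terminal alkyne by HI generated in situ gives the 2-iodo-1-alkene regioselectively.

**Step 6**
Reactants: 9 4-iodopent-4-en-1-ol
Product: 10 4-iodopent-4-enal
Conditions: Dess–Martin periodinane (1.2 equiv), CH2Cl2, 0 °C to rt; used at once
Reagents that add atoms: none
Why: Dess–Martin oxidation gives the aldehyde under neutral conditions that do not touch the vinyl iodide.

**Step 7**
Reactants: 7 (5R)-5-{4-[(4-methoxybenzyl)oxy]-2,2-dimethylbutyl}oxolan-2-one; 10 4-iodopent-4-enal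
Product: 12 (5R)-3-(1-hydroxy-4-iodopent-4-en-1-yl)-5-{4-[(4-methoxybenzyl)oxy]-2,2-dimethylbutyl}oxolan-2-one (diastereomer mixture), via lithium enolate 11 (not isolated)
Conditions: LDA (1.1 equiv), THF, −78 °C; then 10 (1.2 equiv), −78 °C; AcOH quench
Reagents that add atoms: none
Why: Directed aldol addition of the preformed lactone enolate forms the C4–C5 bond, and the two new stereocentres do not matter because both are destroyed in step 8 while C7 is untouched.

**Step 8**
Reactants: 12 (5R)-3-(1-hydroxy-4-iodopent-4-en-1-yl)-5-{4-[(4-methoxybenzyl)oxy]-2,2-dimethylbutyl}oxolan-2-one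
Product: 14 (3E,5S)-3-(4-iodopent-4-en-1-ylidene)-5-{4-[(4-methoxybenzyl)oxy]-2,2-dimethylbutyl}oxolan-2-one, via mesylate 13 (not isolated)
Conditions: MsCl (1.5 equiv), Et3N (3 equiv), CH2Cl2, 0 °C; then DBU (3 equiv), 0 °C to rt
Reagents that add atoms: none
Why: Mesylation and DBU-promoted E1cB elimination through the lactone enolate give the exocyclic alkene under thermodynamic control as the E isomer (chain trans to C=O, as in the target), any minor Z isomer being removed by chromatography, and C7 keeps its configuration (the descriptor changes to S only through CIP priorities).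

**Step 9**
Reactants: 14 (3E,5S)-3-(4-iodopent-4-en-1-ylidene)-5-{4-[(4-methoxybenzyl)oxy]-2,2-dimethylbutyl}oxolan-2-one
Product: 15 (2E,4S)-2-(4-iodopent-4-en-1-ylidene)-8-[(4-methoxybenzyl)oxy]-6,6-dimethyloctane-1,4-diol
Conditions: DIBAL-H (4 equiv), CH2Cl2, −78 to 0 °C; Rochelle salt work-up
Reagents that add atoms: none
Why: DIBAL-H reduces the α-alkylidene lactone by 1,2-addition through the lactol to the (E)-allylic 1,4-diol without touching the vinyl iodide, the PMB ether or the alkene geometry.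

**Step 10**
Reactants: 15 (2E,4S)-2-(4-iodopent-4-en-1-ylidene)-8-[(4-methoxybenzyl)oxy]-6,6-dimethyloctane-1,4-diol
Product: 16 (2E,4S)-1-[(tert-butyldimethylsilyl)oxy]-2-(4-iodopent-4-en-1-ylidene)-8-[(4-methoxybenzyl)oxy]-6,6-dimethyloctan-4-ol
Conditions: TBSCl (1.05 equiv), imidazole (2 equiv), CH2Cl2, 0 °C
Reagents that add atoms: tert-butyldimethylsilyl chloride, CC(C)(C)[Si](C)(C)Cl
Why: Silylation is selective on steric grounds for the unhindered primary allylic hydroxyl over the secondary C7 hydroxyl.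

**Step 11**
Reactants: 16 (2E,4S)-1-[(tert-butyldimethylsilyl)oxy]-2-(4-iodopent-4-en-1-ylidene)-8-[(4-methoxybenzyl)oxy]-6,6-dimethyloctan-4-ol; 17 3-methylbutanoic anhydride
Product: 18 (2E,4S)-1-[(tert-butyldimethylsilyl)oxy]-2-(4-iodopent-4-en-1-ylidene)-8-[(4-methoxybenzyl)oxy]-6,6-dimethyloctan-4-yl 3-methylbutanoate
Conditions: 17 (2 equiv), DMAP (0.2 equiv), Et3N (3 equiv), CH2Cl2, rt
Reagents that add atoms: none
Why: DMAP-catalysed acylation esterifies the secondary alcohol with retention at C7 and installs the isovalerate of the target before any carboxyl group exists that could lactonise onto O7.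

**Step 12**
Reactants: 18 (2E,4S)-1-[(tert-butyldimethylsilyl)oxy]-2-(4-iodopent-4-en-1-ylidene)-8-[(4-methoxybenzyl)oxy]-6,6-dimethyloctan-4-yl 3-methylbutanoate
Product: 19 (2E,4S)-1-[(tert-butyldimethylsilyl)oxy]-8-hydroxy-2-(4-iodopent-4-en-1-ylidene)-6,6-dimethyloctan-4-yl 3-methylbutanoate
Conditions: DDQ (1.3 equiv), CH2Cl2/pH 7 buffer (10:1), 0 °C to rt
Reagents that add atoms: none
Why: Oxidative PMB cleavage by DDQ (hydride abstraction, then hydrolysis of the oxocarbenium ion) frees the primary alcohol while silyl ether, ester, alkenes and vinyl iodide are inert.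

**Step 13**
Reactants: 19 (2E,4S)-1-[(tert-butyldimethylsilyl)oxy]-8-hydroxy-2-(4-iodopent-4-en-1-ylidene)-6,6-dimethyloctan-4-yl 3-methylbutanoate
Product: 20 (2E,4S)-1-[(tert-butyldimethylsilyl)oxy]-2-(4-iodopent-4-en-1-ylidene)-6,6-dimethyl-8-oxooctan-4-yl 3-methylbutanoate
Conditions: Dess–Martin periodinane (1.3 equiv), CH2Cl2, 0 °C to rt
Reagents that add atoms: none
Why: Dess–Martin oxidation gives the C11 aldehyde without epimerisable centres nearby and without touching the other groups.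

**Step 14**
Reactants: 20 (2E,4S)-1-[(tert-butyldimethylsilyl)oxy]-2-(4-iodopent-4-en-1-ylidene)-6,6-dimethyl-8-oxooctan-4-yl 3-methylbutanoate
Product: 21 (1S,3E)-3-{[(tert-butyldimethylsilyl)oxy]methyl}-8-hydroxy-10,10-dimethyl-7-methylidenecycloundec-3-en-1-yl 3-methylbutanoate (mixture of C8 epimers; C8 = skeleton C11)
Conditions: CrCl2 (10 equiv), NiCl2 (2 mol%), degassed DMSO, rt, syringe-pump addition to 2 mM; aqueous work-up
Reagents that add atoms: none
Why: Intramolecular Nozaki–Hiyama–Kishi reaction, in which Ni-catalysed activation of the vinyl iodide and transfer to Cr(III) gives a chemoselective alkenyl nucleophile that adds to the aldehyde under high dilution and closes the 11-membered ring (helped by the cis-in-ring C4=C5 alkene and the gem-dimethyl group), with C11 formed as an epimer mixture that steps 15 and 16 correct.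

**Step 15**
Reactants: 21 (1S,3E)-3-{[(tert-butyldimethylsilyl)oxy]methyl}-8-hydroxy-10,10-dimethyl-7-methylidenecycloundec-3-en-1-yl 3-methylbutanoate
Product: 22 (1S,3E)-3-{[(tert-butyldimethylsilyl)oxy]methyl}-10,10-dimethyl-7-methylidene-8-oxocycloundec-3-en-1-yl 3-methylbutanoate
Conditions: Dess–Martin periodinane (1.5 equiv), CH2Cl2, 0 °C; used at once
Reagents that add atoms: none
Why: Dess–Martin oxidation of the allylic alcohol erases the uncontrolled C11 centre and gives the α-methylene ketone.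

**Step 16**
Reactants: 22 (1S,3E)-3-{[(tert-butyldimethylsilyl)oxy]methyl}-10,10-dimethyl-7-methylidene-8-oxocycloundec-3-en-1-yl 3-methylbutanoate
Product: 23 (1S,3E,8S)-3-{[(tert-butyldimethylsilyl)oxy]methyl}-8-hydroxy-10,10-dimethyl-7-methylidenecycloundec-3-en-1-yl 3-methylbutanoate
Conditions: (R)-2-methyl-CBS-oxazaborolidine (0.3 equiv), catecholborane (2 equiv), toluene, −78 to −40 °C
Reagents that add atoms: none
Why: Corey–Bakshi–Shibata reduction, in which the (R)-oxazaborolidine binds the ketone with the alkenyl carbon C1 as the large group and delivers hydride to one face, sets C11 as S under catalyst control with exclusive 1,2-reduction.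

**Step 17**
Reactants: 23 (1S,3E,8S)-3-{[(tert-butyldimethylsilyl)oxy]methyl}-8-hydroxy-10,10-dimethyl-7-methylidenecycloundec-3-en-1-yl 3-methylbutanoate
Product: 24 (1S,3E,8S)-8-hydroxy-3-(hydroxymethyl)-10,10-dimethyl-7-methylidenecycloundec-3-en-1-yl 3-methylbutanoate
Conditions: HF·pyridine, pyridine, THF, 0 °C to rt
Reagents that add atoms: none
Why: Fluoride-mediated desilylation under buffered, non-basic conditions removes the primary TBS ether without cleaving or migrating the isovalerate.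

**Step 18**
Reactants: 24 (1S,3E,8S)-8-hydroxy-3-(hydroxymethyl)-10,10-dimethyl-7-methylidenecycloundec-3-en-1-yl 3-methylbutanoate
Product: 25 (1S,3E,8S)-3-formyl-8-hydroxy-10,10-dimethyl-7-methylidenecycloundec-3-en-1-yl 3-methylbutanoate
Conditions: TEMPO (15 mol%), PhI(OAc)2 (1.2 equiv), CH2Cl2, rt
Reagents that add atoms: none
Why: TEMPO/PhI(OAc)2 oxidation is selective for the primary allylic alcohol over the hindered secondary alcohol at C11 and gives the (E)-enal without isomerisation.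

**Step 19**
Reactants: 25 (1S,3E,8S)-3-formyl-8-hydroxy-10,10-dimethyl-7-methylidenecycloundec-3-en-1-yl 3-methylbutanoate
Product: 26 (1E,6S,10S)-6-hydroxy-8,8-dimethyl-5-methylidene-10-[(3-methylbutanoyl)oxy]cycloundec-1-ene-1-carboxylic acid (target)
Conditions: NaClO2, NaH2PO4, 2-methyl-2-butene, t-BuOH/H2O, 0 °C to rt
Reagents that add atoms: sodium chlorite, [Na+].[O-]Cl=O
Why: Pinnick (Lindgren–Kraus) oxidation converts the enal into the carboxylic acid without touching the alkenes (2-methyl-2-butene scavenges HOCl), the free alcohol or the ester.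

**Compound list**
1 | 3,3-dimethylpentane-1,5-diol | OCCC(C)(C)CCO | starting material
2 | 5-[(4-methoxybenzyl)oxy]-3,3-dimethylpentan-1-ol | COc1ccc(COCCC(C)(C)CCO)cc1 | intermediate
3 | 5-[(4-methoxybenzyl)oxy]-3,3-dimethylpentanal | COc1ccc(COCCC(C)(C)CC=O)cc1 | intermediate
4 | methyl acrylate | C=CC(=O)OC | starting material
5 | methyl 8-[(4-methoxybenzyl)oxy]-6,6-dimethyl-4-oxooctanoate | COC(=O)CCC(=O)CC(C)(C)CCOCc1ccc(OC)cc1 | intermediate
6 | methyl (4R)-4-hydroxy-8-[(4-methoxybenzyl)oxy]-6,6-dimethyloctanoate | COC(=O)CC[C@@H](O)CC(C)(C)CCOCc1ccc(OC)cc1 | intermediate (not isolated)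
7 | (5R)-5-{4-[(4-methoxybenzyl)oxy]-2,2-dimethylbutyl}oxolan-2-one | O=C1CC[C@H](CC(C)(C)CCOCc2ccc(OC)cc2)O1 | intermediate
8 | pent-4-yn-1-ol | C#CCCCO | starting material
9 | 4-iodopent-4-en-1-ol | C=C(I)CCCO | intermediate
10 | 4-iodopent-4-enal | C=C(I)CCC=O | intermediate
11 | lithium (5R)-5-{4-[(4-methoxybenzyl)oxy]-2,2-dimethylbutyl}-4,5-dihydrofuran-2-olate (lithium enolate of 7) | [Li+].[O-]C1=CC[C@H](CC(C)(C)CCOCc2ccc(OC)cc2)O1 | intermediate (not isolated)
12 | (5R)-3-(1-hydroxy-4-iodopent-4-en-1-yl)-5-{4-[(4-methoxybenzyl)oxy]-2,2-dimethylbutyl}oxolan-2-one (diastereomer mixture) | O=C1C(C(O)CCC(I)=C)C[C@H](CC(C)(C)CCOCc2ccc(OC)cc2)O1 | intermediate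
13 | 4-iodo-1-[(5R)-5-{4-[(4-methoxybenzyl)oxy]-2,2-dimethylbutyl}-2-oxooxolan-3-yl]pent-4-en-1-yl methanesulfonate (diastereomer mixture) | O=C1C(C(OS(C)(=O)=O)CCC(I)=C)C[C@H](CC(C)(C)CCOCc2ccc(OC)cc2)O1 | intermediate (not isolated)
14 | (3E,5S)-3-(4-iodopent-4-en-1-ylidene)-5-{4-[(4-methoxybenzyl)oxy]-2,2-dimethylbutyl}oxolan-2-one | O=C1/C(=C/CCC(I)=C)C[C@H](CC(C)(C)CCOCc2ccc(OC)cc2)O1 | intermediate
15 | (2E,4S)-2-(4-iodopent-4-en-1-ylidene)-8-[(4-methoxybenzyl)oxy]-6,6-dimethyloctane-1,4-diol | OC/C(=C/CCC(I)=C)C[C@@H](O)CC(C)(C)CCOCc1ccc(OC)cc1 | intermediate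
16 | (2E,4S)-1-[(tert-butyldimethylsilyl)oxy]-2-(4-iodopent-4-en-1-ylidene)-8-[(4-methoxybenzyl)oxy]-6,6-dimethyloctan-4-ol | CC(C)(C)[Si](C)(C)OC/C(=C/CCC(I)=C)C[C@@H](O)CC(C)(C)CCOCc1ccc(OC)cc1 | intermediate
17 | 3-methylbutanoic anhydride (isovaleric anhydride) | CC(C)CC(=O)OC(=O)CC(C)C | starting material
18 | (2E,4S)-1-[(tert-butyldimethylsilyl)oxy]-2-(4-iodopent-4-en-1-ylidene)-8-[(4-methoxybenzyl)oxy]-6,6-dimethyloctan-4-yl 3-methylbutanoate | CC(C)(C)[Si](C)(C)OC/C(=C/CCC(I)=C)C[C@@H](OC(=O)CC(C)C)CC(C)(C)CCOCc1ccc(OC)cc1 | intermediate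
19 | (2E,4S)-1-[(tert-butyldimethylsilyl)oxy]-8-hydroxy-2-(4-iodopent-4-en-1-ylidene)-6,6-dimethyloctan-4-yl 3-methylbutanoate | CC(C)(C)[Si](C)(C)OC/C(=C/CCC(I)=C)C[C@@H](OC(=O)CC(C)C)CC(C)(C)CCO | intermediate
20 | (2E,4S)-1-[(tert-butyldimethylsilyl)oxy]-2-(4-iodopent-4-en-1-ylidene)-6,6-dimethyl-8-oxooctan-4-yl 3-methylbutanoate | CC(C)(C)[Si](C)(C)OC/C(=C/CCC(I)=C)C[C@@H](OC(=O)CC(C)C)CC(C)(C)CC=O | intermediate
21 | (1S,3E)-3-{[(tert-butyldimethylsilyl)oxy]methyl}-8-hydroxy-10,10-dimethyl-7-methylidenecycloundec-3-en-1-yl 3-methylbutanoate (C8 epimer mixture) | C=C1CC/C=C(/CO[Si](C)(C)C(C)(C)C)C[C@@H](OC(=O)CC(C)C)CC(C)(C)CC1O | intermediate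
22 | (1S,3E)-3-{[(tert-butyldimethylsilyl)oxy]methyl}-10,10-dimethyl-7-methylidene-8-oxocycloundec-3-en-1-yl 3-methylbutanoate | C=C1CC/C=C(/CO[Si](C)(C)C(C)(C)C)C[C@@H](OC(=O)CC(C)C)CC(C)(C)CC1=O | intermediate
23 | (1S,3E,8S)-3-{[(tert-butyldimethylsilyl)oxy]methyl}-8-hydroxy-10,10-dimethyl-7-methylidenecycloundec-3-en-1-yl 3-methylbutanoate | C=C1CC/C=C(/CO[Si](C)(C)C(C)(C)C)C[C@@H](OC(=O)CC(C)C)CC(C)(C)C[C@@H]1O | intermediate
24 | (1S,3E,8S)-8-hydroxy-3-(hydroxymethyl)-10,10-dimethyl-7-methylidenecycloundec-3-en-1-yl 3-methylbutanoate | C=C1CC/C=C(/CO)C[C@@H](OC(=O)CC(C)C)CC(C)(C)C[C@@H]1O | intermediate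
25 | (1S,3E,8S)-3-formyl-8-hydroxy-10,10-dimethyl-7-methylidenecycloundec-3-en-1-yl 3-methylbutanoate | C=C1CC/C=C(/C=O)C[C@@H](OC(=O)CC(C)C)CC(C)(C)C[C@@H]1O | intermediate
26 | (1E,6S,10S)-6-hydroxy-8,8-dimethyl-5-methylidene-10-[(3-methylbutanoyl)oxy]cycloundec-1-ene-1-carboxylic acid | C=C1CC/C=C(/C(=O)O)C[C@@H](OC(=O)CC(C)C)CC(C)(C)C[C@@H]1O | target

**Totals**
Total step count: 19.
Longest linear sequence: 17 steps (steps 1–4 and 7–19, from 1 to 26); steps 5–6 are a two-step side branch to aldehyde 10.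

**Three steps most likely to fail, each with one fallback**

Step 14 (NHK closure of the 11-membered ring; risk of oligomers or low conversion). The fallback sets out from aldehyde 20 and comes back at enone 22, replacing steps 14 and 15 by a Pd-catalysed acylative ring closure. Iodine–tin exchange with hexamethylditin and Pd(PPh3)4 (toluene, 80 °C) gives (2E,4S)-1-[(tert-butyldimethylsilyl)oxy]-6,6-dimethyl-8-oxo-2-[4-(trimethylstannyl)pent-4-en-1-ylidene]octan-4-yl 3-methylbutanoate F3. Buffered Pinnick oxidation (NaClO2, NaH2PO4, 2-methyl-2-butene) gives (5S,7E)-8-[(tert-butyldimethylsilyl)oxy]-3,3-dimethyl-5-[(3-methylbutanoyl)oxy]-7-[4-(trimethylstannyl)pent-4-en-1-ylidene]octanoic acid F4. Ghosez's reagent (1-chloro-N,N,2-trimethylprop-1-en-1-amine, CH2Cl2, 0 °C) gives (5S,7E)-8-[(tert-butyldimethylsilyl)oxy]-3,3-dimethyl-5-[(3-methylbutanoyl)oxy]-7-[4-(trimethylstannyl)pent-4-en-1-ylidene]octanoyl chloride F5. Slow addition of this to Pd2(dba)3/tri(2-furyl)phosphine in toluene at 80 °C (1 mM) closes the ring by intramolecular Stille acylation and gives 22 directly.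

Step 16 (CBS reduction of the macrocyclic α-methylene ketone; the ring may override the catalyst). The fallback sets out from the epimer mixture 21 and comes back at 23, replacing catalyst-controlled reduction by separation and stereoinversion. Chromatography of 21 gives 23 and its epimer (1S,3E,8R)-3-{[(tert-butyldimethylsilyl)oxy]methyl}-8-hydroxy-10,10-dimethyl-7-methylidenecycloundec-3-en-1-yl 3-methylbutanoate F6. Mitsunobu inversion of this epimer with chloroacetic acid (PPh3, DIAD, toluene, 0 °C) gives (1S,3E,8S)-3-{[(tert-butyldimethylsilyl)oxy]methyl}-8-[(chloroacetyl)oxy]-10,10-dimethyl-7-methylidenecycloundec-3-en-1-yl 3-methylbutanoate F7. Selective methanolysis of the labile chloroacetate (cat. K2CO3, MeOH, 0 °C; the hindered isovalerate survives) returns 23.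

Step 3 (Stetter addition; acyloin formation or acrylate oligomerisation may dominate). The fallback sets out from aldehyde 3 and comes back at keto ester 5, replacing the acyl-anion addition by homologation, alkylation and decarboxylation. Roskamp reaction of 3 with ethyl diazoacetate (cat. SnCl2, CH2Cl2, rt) gives ethyl 7-[(4-methoxybenzyl)oxy]-5,5-dimethyl-3-oxoheptanoate F1. Alkylation with methyl bromoacetate (K2CO3, acetone, 50 °C) gives 1-ethyl 4-methyl 2-{5-[(4-methoxybenzyl)oxy]-3,3-dimethylpentanoyl}butanedioate F2. Krapcho dealkoxycarbonylation (LiCl, wet DMSO, 140 °C) removes only the activated β-keto ester group and gives 5.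

**Further compounds**
F1 | step 3 | ethyl 7-[(4-methoxybenzyl)oxy]-5,5-dimethyl-3-oxoheptanoate | CCOC(=O)CC(=O)CC(C)(C)CCOCc1ccc(OC)cc1
F2 | step 3 | 1-ethyl 4-methyl 2-{5-[(4-methoxybenzyl)oxy]-3,3-dimethylpentanoyl}butanedioate | CCOC(=O)C(CC(=O)OC)C(=O)CC(C)(C)CCOCc1ccc(OC)cc1
F3 | step 14 | (2E,4S)-1-[(tert-butyldimethylsilyl)oxy]-6,6-dimethyl-8-oxo-2-[4-(trimethylstannyl)pent-4-en-1-ylidene]octan-4-yl 3-methylbutanoate | CC(C)(C)[Si](C)(C)OC/C(=C/CCC(=C)[Sn](C)(C)C)C[C@@H](OC(=O)CC(C)C)CC(C)(C)CC=O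
F4 | step 14 | (5S,7E)-8-[(tert-butyldimethylsilyl)oxy]-3,3-dimethyl-5-[(3-methylbutanoyl)oxy]-7-[4-(trimethylstannyl)pent-4-en-1-ylidene]octanoic acid | CC(C)(C)[Si](C)(C)OC/C(=C/CCC(=C)[Sn](C)(C)C)C[C@@H](OC(=O)CC(C)C)CC(C)(C)CC(=O)O
F5 | step 14 | (5S,7E)-8-[(tert-butyldimethylsilyl)oxy]-3,3-dimethyl-5-[(3-methylbutanoyl)oxy]-7-[4-(trimethylstannyl)pent-4-en-1-ylidene]octanoyl chloride | CC(C)(C)[Si](C)(C)OC/C(=C/CCC(=C)[Sn](C)(C)C)C[C@@H](OC(=O)CC(C)C)CC(C)(C)CC(=O)Cl
F6 | step 16 | (1S,3E,8R)-3-{[(tert-butyldimethylsilyl)oxy]methyl}-8-hydroxy-10,10-dimethyl-7-methylidenecycloundec-3-en-1-yl 3-methylbutanoate | C=C1CC/C=C(/CO[Si](C)(C)C(C)(C)C)C[C@@H](OC(=O)CC(C)C)CC(C)(C)C[C@H]1O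
F7 | step 16 | (1S,3E,8S)-3-{[(tert-butyldimethylsilyl)oxy]methyl}-8-[(chloroacetyl)oxy]-10,10-dimethyl-7-methylidenecycloundec-3-en-1-yl 3-methylbutanoate | C=C1CC/C=C(/CO[Si](C)(C)C(C)(C)C)C[C@@H](OC(=O)CC(C)C)CC(C)(C)C[C@@H]1OC(=O)CCl
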